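**Retrosynthetic overview**

1. Ring A is the quinone that carries the 2-(2-methoxyphenyl)ethyl group and ring B the quinone that carries the 2-phenylethyl group; the last step only cleaves the two quinonyl isopropyl ethers of biquinone 17 (BCl3).
2. Key disconnection (step 7), made in both rings at once: the bond from the carbonyl carbon flanked by C–CH3 to the ring carbon that carries the other quinone (6π electrocyclisation of a dienylketene) and the bond from the other carbonyl carbon to the arylethyl-bearing carbon (C–Li addition). This leads to two molecules of cyclobutenedione 12 and one 3,6-dimetallated octa-3,5-diene made from 9.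
3. Enabling feature: each quinone ring is a four-carbon arc C(=O)–C(CH3)=C(OH)–C(=O), a ring-opened methylsquarate, closed by one C=C whose carbons carry the arylethyl chain and the inter-ring bond. The two C=C units are joined by the inter-ring σ bond, so the four non-squarate carbons of rings A and B form one buta-1,3-diene, and the two rings differ only in a remote OCH3.
4. The unsymmetrical diene 9 comes from Stille union of vinyl iodide 2 (IBr adduct of 4-phenylbut-1-yne) with distannane 8 (cis-distannation of alkyne 7).
5. Ring order: no carbocycle is made before step 7; rings B and A are both closed in step 7.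

Key step: step 7

Remark: the target has no stereocentre and is drawn without a descriptor for the tetra-ortho-substituted inter-ring axis, so the axis is treated as unassigned (racemic or freely equilibrating) and no step addresses it.

**Route**

Step 1
Reactants: 1 4-phenylbut-1-yne
Product: 2 (E)-(3-bromo-4-iodobut-3-en-1-yl)benzene
Conditions: IBr (1.05 equiv), CH2Cl2, −78 → 0 °C, dark
Reagents that add atoms: iodine monobromide, IBr
Why: Electrophilic iodobromination of a terminal alkyne: the iodonium ion formed at the terminal carbon should be opened anti by bromide at the internal (Markovnikov) carbon, giving the E bromo-iodoalkene, and the unactivated phenyl ring is inert to IBr.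

Step 2
Reactants: 3 trimethyl(prop-1-yn-1-yl)silane; 4 1-(bromomethyl)-2-methoxybenzene
Product: 6 [4-(2-methoxyphenyl)but-1-yn-1-yl]trimethylsilane, via lithiated silylpropyne 5 (not isolated)
Conditions: n-BuLi, THF, −78 → −20 °C; then 4, −78 → 23 °C
Reagents that add atoms: none
Why: Propargylic lithiation of the silyl-capped propyne followed by SN2 alkylation with the benzylic bromide; the silyl group blocks the acetylenic position and disfavours allenyl products.

Step 3
Reactants: 6 [4-(2-methoxyphenyl)but-1-yn-1-yl]trimethylsilane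
Product: 7 1-(but-3-yn-1-yl)-2-methoxybenzene
Conditions: K2CO3 (cat.), MeOH, 23 °C
Reagents that add atoms: none
Why: Base-catalysed methanolysis of the alkynyl C–Si bond (protodesilylation) should free the terminal alkyne and leave the aryl methyl ether untouched.

Step 4
Reactants: 7 1-(but-3-yn-1-yl)-2-methoxybenzene
Product: 8 [(Z)-4-(2-methoxyphenyl)but-1-ene-1,2-diyl]bis(trimethylstannane)
Conditions: Me3SnSnMe3 (1.05 equiv), Pd(PPh3)4 (2 mol%), THF, 65 °C
Reagents that add atoms: hexamethylditin, C[Sn](C)(C)[Sn](C)(C)C
Why: Palladium-catalysed cis-distannation of a terminal alkyne: zerovalent palladium inserts into the Sn–Sn bond and delivers both stannyl groups to the same face, which fixes the Z geometry.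

Step 5
Reactants: 2 (E)-(3-bromo-4-iodobut-3-en-1-yl)benzene; 8 [(Z)-4-(2-methoxyphenyl)but-1-ene-1,2-diyl]bis(trimethylstannane)
Product: 9 [(3Z,5E)-6-bromo-1-(2-methoxyphenyl)-8-phenylocta-3,5-dien-3-yl]trimethylstannane
Conditions: PdCl2(MeCN)2 (5 mol%), DMF, 23 °C
Reagents that add atoms: none
Why: Stille coupling (divalent palladium precatalyst reduced in situ to zerovalent palladium): oxidative addition should occur at C–I much faster than at the internal C–Br, the unhindered terminal CH–SnMe3 should transmetalate in preference to the α-branched internal C–SnMe3, and both alkene geometries are retained, which sets the 3Z,5E diene.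

Step 6
Reactants: 10 3,4-di(propan-2-yloxy)cyclobut-3-ene-1,2-dione (diisopropyl squarate)
Product: 12 3-methyl-4-(propan-2-yloxy)cyclobut-3-ene-1,2-dione, via lithium alkoxide adduct 11 (not isolated)
Conditions: MeLi (1.05 equiv), THF, −78 °C; then (CF3CO)2O, −78 → 0 °C
Reagents that add atoms: methyllithium, [Li]C
Why: 1,2-Addition of MeLi to one vinylogous-ester carbonyl of the squarate, then trifluoroacetylation and ionisation of the tertiary carbinol with loss of one isopropyl group (squarate-to-cyclobutenedione transposition), should give the 3-alkoxy-4-methyl dione.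

Step 7
Reactants: 9 [(3Z,5E)-6-bromo-1-(2-methoxyphenyl)-8-phenylocta-3,5-dien-3-yl]trimethylstannane; 12 3-methyl-4-(propan-2-yloxy)cyclobut-3-ene-1,2-dione (2.5 equiv)
Product: 17 2-[2-(2-methoxyphenyl)ethyl]-5,5'-dimethyl-2'-(2-phenylethyl)-4,4'-di(propan-2-yloxy)[1,1'-bi(cyclohexa-1,4-diene)]-3,3',6,6'-tetrone, via monolithiated bromodiene 13 (not isolated), via dilithiodiene 14 (not isolated), via bis-cyclobutenol 15 (not isolated), via bis-hydroquinone 16 (not isolated)
Conditions: MeLi (1.05 equiv), THF, −78 → −40 °C; t-BuLi (2.1 equiv), −78 °C; cannulate into 12, THF, −78 °C; sat. aq NH4Cl; crude in toluene, 110 °C; then Ag2O, MgSO4, Et2O, 23 °C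
Reagents that add atoms: none
Why: Sn/Li exchange (MeLi) and Br/Li exchange (t-BuLi) should convert 9 into dilithiodiene 14 with both geometries retained; each C–Li adds 1,2 to the ketone-like carbonyl of 12 (the one next to the O-isopropyl-bearing carbon, the other being a deactivated vinylogous ester) to give 15, and on heating each 4-alkenyl-4-hydroxycyclobutenone opens by conrotatory 4π ring opening (hydroxyl rotating outward) to a dienylketene that closes and enolises to bis-hydroquinone 16, which Ag2O dehydrogenates to 17. The closest known reaction type is the Moore–Liebeskind ring expansion of 4-alkenyl-4-hydroxycyclobutenones to hydroquinones and quinones, used here twice on one diene. Rings A and B are closed in the same way, by thermal disrotatory 6π electrocyclisation in which the ketene carbon (the future carbonyl flanked by C–CH3) bonds to the inner diene carbon (the future inter-ring carbon); the preceding C–Li additions only attach the four-membered rings. No persistent stereocentre is created: the two carbinol centres of 15 form as a diastereomer mixture and are erased on aromatisation, and only the unassigned biaryl axis remains. The step needs (a) regiocontrol, which follows from the site of carbonyl addition and places methyl next to the carbonyl that bonds to the inter-ring carbon, (b) two separate additions rather than both C–Li bonds attacking one dione, which the E geometry at the bromide-derived end secures because neither lithiated terminus can reach the cyclobutenone at the other end without a trans double bond in a six-membered ring (helped by inverse addition to excess 12), and (c) 6π rather than 8π closure, which geometry enforces at the E end and the irreversible aromatisation after 6π closure enforces at the Z end.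

Step 8
Reactants: 17 2-[2-(2-methoxyphenyl)ethyl]-5,5'-dimethyl-2'-(2-phenylethyl)-4,4'-di(propan-2-yloxy)[1,1'-bi(cyclohexa-1,4-diene)]-3,3',6,6'-tetrone
Product: 18 4,4'-dihydroxy-2-[2-(2-methoxyphenyl)ethyl]-5,5'-dimethyl-2'-(2-phenylethyl)[1,1'-bi(cyclohexa-1,4-diene)]-3,3',6,6'-tetrone (target)
Conditions: BCl3 (6 equiv), CH2Cl2, −78 → 0 °C; then H2O
Reagents that add atoms: none
Why: Lewis-acid dealkylation of the two isopropyl vinylogous esters: BCl3 chelated between the ring carbonyl and the neighbouring ether oxygen should release the secondary alkyl group as 2-chloropropane, while the non-chelated anisole methyl ether is not cleaved at or below 0 °C.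

**Compound list**

1 | 4-phenylbut-1-yne | C#CCCc1ccccc1 | starting material
2 | (E)-(3-bromo-4-iodobut-3-en-1-yl)benzene | Br/C(CCc1ccccc1)=C/I | intermediate
3 | trimethyl(prop-1-yn-1-yl)silane | CC#C[Si](C)(C)C | starting material
4 | 1-(bromomethyl)-2-methoxybenzene | COc1ccccc1CBr | starting material
5 | [3-(trimethylsilyl)prop-2-yn-1-yl]lithium | [Li]CC#C[Si](C)(C)C | intermediate
6 | [4-(2-methoxyphenyl)but-1-yn-1-yl]trimethylsilane | COc1ccccc1CCC#C[Si](C)(C)C | intermediate
7 | 1-(but-3-yn-1-yl)-2-methoxybenzene | COc1ccccc1CCC#C | intermediate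
8 | [(Z)-4-(2-methoxyphenyl)but-1-ene-1,2-diyl]bis(trimethylstannane) | COc1ccccc1CC/C([Sn](C)(C)C)=C/[Sn](C)(C)C | intermediate
9 | [(3Z,5E)-6-bromo-1-(2-methoxyphenyl)-8-phenylocta-3,5-dien-3-yl]trimethylstannane | COc1ccccc1CC/C([Sn](C)(C)C)=C/C=C(Br)\CCc1ccccc1 | intermediate
10 | 3,4-di(propan-2-yloxy)cyclobut-3-ene-1,2-dione | CC(C)OC1=C(OC(C)C)C(=O)C1=O | starting material
11 | lithium 1-methyl-4-oxo-2,3-di(propan-2-yloxy)cyclobut-2-en-1-olate (racemic) | CC1([O-])C(OC(C)C)=C(OC(C)C)C1=O.[Li+] | intermediate
12 | 3-methyl-4-(propan-2-yloxy)cyclobut-3-ene-1,2-dione | CC1=C(OC(C)C)C(=O)C1=O | intermediate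
13 | [(3E,5E)-6-bromo-1-(2-methoxyphenyl)-8-phenylocta-3,5-dien-3-yl]lithium (geometry of 9 retained; the descriptor changes because lithium ranks below carbon) | COc1ccccc1CC/C([Li])=C/C=C(Br)\CCc1ccccc1 | intermediate
14 | [(3E,5Z)-1-(2-methoxyphenyl)-8-phenylocta-3,5-diene-3,6-diyl]dilithium (geometry of 9 retained) | COc1ccccc1CC/C([Li])=C/C=C([Li])\CCc1ccccc1 | intermediate
15 | 4,4'-[(3Z,5E)-1-(2-methoxyphenyl)-8-phenylocta-3,5-diene-3,6-diyl]bis[4-hydroxy-2-methyl-3-(propan-2-yloxy)cyclobut-2-en-1-one] (mixture of diastereomers at the two carbinol carbons) | COc1ccccc1CC/C(C1(O)C(OC(C)C)=C(C)C1=O)=C/C=C(C1(O)C(OC(C)C)=C(C)C1=O)\CCc1ccccc1 | intermediate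
16 | 6-[2-(2-methoxyphenyl)ethyl]-3,3'-dimethyl-6'-(2-phenylethyl)-4,4'-di(propan-2-yloxy)[1,1'-biphenyl]-2,2',5,5'-tetrol | COc1ccccc1CCc1c(O)c(OC(C)C)c(C)c(O)c1-c1c(O)c(C)c(OC(C)C)c(O)c1CCc1ccccc1 | intermediate
17 | 2-[2-(2-methoxyphenyl)ethyl]-5,5'-dimethyl-2'-(2-phenylethyl)-4,4'-di(propan-2-yloxy)[1,1'-bi(cyclohexa-1,4-diene)]-3,3',6,6'-tetrone | COc1ccccc1CCC1=C(C2=C(CCc3ccccc3)C(=O)C(OC(C)C)=C(C)C2=O)C(=O)C(C)=C(OC(C)C)C1=O | intermediate
18 | 4,4'-dihydroxy-2-[2-(2-methoxyphenyl)ethyl]-5,5'-dimethyl-2'-(2-phenylethyl)[1,1'-bi(cyclohexa-1,4-diene)]-3,3',6,6'-tetrone | COc1ccccc1CCC1=C(C2=C(CCc3ccccc3)C(=O)C(O)=C(C)C2=O)C(=O)C(C)=C(O)C1=O | target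

**Step count and risks**

Total step count: 8. Longest linear sequence: 6 steps (steps 2, 3, 4, 5, 7, 8); steps 1 and 6 are side branches.

Steps most likely to fail:

1. Step 7. Possible failures are incomplete double metalation or double addition (protonation of one C–Li, mono-adducts, oligomers in which two lithiated termini meet one dione) and, on heating, stalling or diversion of the second ring closure at the Z-configured terminus, where the already formed aryl ring must sit on the inside of the closing triene. The fallback builds the two rings one after the other and sets out from 9. MeLi alone exchanges only tin and gives 13, which is added to 12 to give the mono-cyclobutenol F1. Thermolysis (toluene, 110 °C) gives the bromoalkenyl hydroquinone F2, which is methylated (Me2SO4, K2CO3, acetone) to the dimethyl ether F3. Br/Li exchange of F3 (t-BuLi, THF, −78 °C) and addition to 12 gives the second cyclobutenol F4, whose thermolysis gives the mixed hydroquinone–dimethoxyarene F5 by the same 6π closure at the E-configured terminus. Oxidation of F5 with (NH4)2Ce(NO3)6 (tetravalent cerium, MeCN/H2O, 0 °C) turns the hydroquinone ring and, by oxidative demethylation, the dimethoxyarene ring into quinones, so the fallback comes back to the route at 17.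

2. Step 5. Possible failures are transmetalation from the internal tin, further coupling at the vinylic bromides of 2 and 9 (oligomers), and protodestannylation of 9 on work-up. The fallback replaces the tin-based union by a silicon/boron-based one and sets out from 7 and 2. Palladium-catalysed cis-silylboration of 7 with PhMe2Si–Bpin (Pd(OAc)2, 1,1,3,3-tetramethylbutyl isocyanide, toluene, 110 °C) gives the silyl boronate F6, with boron on the terminal carbon. Suzuki–Miyaura coupling of F6 with 2 (Pd(PPh3)4, aq K3PO4, THF, 40 °C) gives the silyl bromo diene F7; the nucleophile carries no tin or halogen, so it cannot couple with itself. Iododesilylation with retention (N-iodosuccinimide, MeCN, 0 °C) gives the iodo bromo diene F8. Double halogen–lithium exchange of F8 (t-BuLi, 4.2 equiv, THF, −78 °C) gives 14, where the fallback comes back to the route inside step 7.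

3. Step 8. Possible failures are incomplete cleavage of the second, more hindered isopropyl ether and Lewis-acid-induced decomposition of the electron-poor biquinone. The fallback moves the dealkylation to the hydroquinone oxidation level and sets out from 17. Reduction with Na2S2O4 (EtOAc/H2O) gives 16, in which the isopropyl groups are ordinary aryl ethers. BCl3 (CH2Cl2, −78 → 0 °C) cleaves them to the hexahydroxybiphenyl F9. Oxidation of F9 in air (or with Ag2O, Et2O) gives the two hydroxy-para-quinone rings, so the fallback comes back to the route at 18.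

**Further compounds**

F1 | step 7 | 4-[(3Z,5E)-6-bromo-1-(2-methoxyphenyl)-8-phenylocta-3,5-dien-3-yl]-4-hydroxy-2-methyl-3-(propan-2-yloxy)cyclobut-2-en-1-one (racemic) | COc1ccccc1CC/C(C1(O)C(OC(C)C)=C(C)C1=O)=C/C=C(Br)\CCc1ccccc1
F2 | step 7 | 2-[(E)-2-bromo-4-phenylbut-1-en-1-yl]-3-[2-(2-methoxyphenyl)ethyl]-6-methyl-5-(propan-2-yloxy)benzene-1,4-diol | COc1ccccc1CCc1c(O)c(OC(C)C)c(C)c(O)c1/C=C(Br)\CCc1ccccc1
F3 | step 7 | 1-[(E)-2-bromo-4-phenylbut-1-en-1-yl]-2,5-dimethoxy-6-[2-(2-methoxyphenyl)ethyl]-3-methyl-4-(propan-2-yloxy)benzene | COc1ccccc1CCc1c(OC)c(OC(C)C)c(C)c(OC)c1/C=C(Br)\CCc1ccccc1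
F4 | step 7 | 4-[(E)-1-{2,5-dimethoxy-6-[2-(2-methoxyphenyl)ethyl]-3-methyl-4-(propan-2-yloxy)phenyl}-4-phenylbut-1-en-2-yl]-4-hydroxy-2-methyl-3-(propan-2-yloxy)cyclobut-2-en-1-one (racemic) | COc1ccccc1CCc1c(OC)c(OC(C)C)c(C)c(OC)c1/C=C(\CCc1ccccc1)C1(O)C(OC(C)C)=C(C)C1=O
F5 | step 7 | 2',5'-dimethoxy-6'-[2-(2-methoxyphenyl)ethyl]-3,3'-dimethyl-6-(2-phenylethyl)-4,4'-di(propan-2-yloxy)[1,1'-biphenyl]-2,5-diol | COc1ccccc1CCc1c(OC)c(OC(C)C)c(C)c(OC)c1-c1c(O)c(C)c(OC(C)C)c(O)c1CCc1ccccc1
F6 | step 5 | 2-[(Z)-2-[dimethyl(phenyl)silyl]-4-(2-methoxyphenyl)but-1-en-1-yl]-4,4,5,5-tetramethyl-1,3,2-dioxaborolane | COc1ccccc1CC/C([Si](C)(C)c1ccccc1)=C/B1OC(C)(C)C(C)(C)O1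
F7 | step 5 | [(3Z,5E)-6-bromo-1-(2-methoxyphenyl)-8-phenylocta-3,5-dien-3-yl]dimethyl(phenyl)silane | COc1ccccc1CC/C([Si](C)(C)c1ccccc1)=C/C=C(Br)\CCc1ccccc1
F8 | step 5 | 1-[(3Z,5E)-6-bromo-3-iodo-8-phenylocta-3,5-dien-1-yl]-2-methoxybenzene | COc1ccccc1CC/C(I)=C/C=C(Br)\CCc1ccccc1
F9 | step 8 | 6-[2-(2-methoxyphenyl)ethyl]-3,3'-dimethyl-6'-(2-phenylethyl)[1,1'-biphenyl]-2,2',4,4',5,5'-hexol | COc1ccccc1CCc1c(O)c(O)c(C)c(O)c1-c1c(O)c(C)c(O)c(O)c1CCc1ccccc1
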